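**Retrosynthetic overview**

1. The (E)-CH=CH-C(CH3)2OH arm is traced back to a prenyl group (hydroxyselenation, then selenoxide syn-elimination), and the aryl ester to a phenol plus (S)-3-acetoxybutanoic acid from the chiral pool.
2. The ortho-prenylphenol is cut at the bond between ring carbon 3 and the prenyl CH2: aromatic Claisen rearrangement of the O-(1,1-dimethylallyl) ether of methyl 4-hydroxycinnamate.
3. Feature on which this rests: the five-carbon arm on ring carbon 3 sits ortho to the oxygen on ring carbon 4, and the para carbon (ring carbon 1) is occupied by the acrylate. An allyl unit leaving oxygen can therefore end only on carbon 3 (carbon 5 is equivalent by symmetry).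
4. The tertiary allyl ether comes from copper-catalysed O-propargylation with 3-chloro-3-methylbut-1-yne followed by semihydrogenation.
5. No ring is formed at any stage; the benzene ring is bought with the cinnamate already in place.

Key step: step 3

Remark: the only stereocentre, the acetoxy-bearing carbon, is (S) in the target; it is bought as (S)-3-hydroxybutanoic acid and no step makes or breaks a bond at it.

**Route**

Step 1
Reactants: 1 methyl (E)-3-(4-hydroxyphenyl)acrylate (methyl 4-hydroxycinnamate); 2 3-chloro-3-methylbut-1-yne
Product: 3 methyl (E)-3-[4-(2-methylbut-3-yn-2-yloxy)phenyl]acrylate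
Conditions: 2 (1.5 equiv), DBU (1.6 equiv), CuCl2·2H2O (cat.), MeCN, 0 °C
Reagents that add atoms: none
Why: Copper-catalysed O-propargylation of a phenol with a tertiary propargylic chloride (DBU/CuCl2 conditions), which alkylates the phenoxide at the hindered tertiary carbon while the enoate ester is inert at 0 °C.

Step 2
Reactants: 3 methyl (E)-3-[4-(2-methylbut-3-yn-2-yloxy)phenyl]acrylate
Product: 4 methyl (E)-3-[4-(2-methylbut-3-en-2-yloxy)phenyl]acrylate
Conditions: H2 (1 atm), Pd/CaCO3 poisoned with Pb(OAc)2, quinoline, EtOAc, rt, stopped at 1 equiv H2
Reagents that add atoms: none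
Why: Lindlar semihydrogenation, in which the poisoned catalyst reduces the terminal alkyne faster than any alkene, so the conjugated trans-enoate and the new vinyl group should persist when uptake is stopped at one equivalent.

Step 3
Reactants: 4 methyl (E)-3-[4-(2-methylbut-3-en-2-yloxy)phenyl]acrylate
Product: 6 methyl (E)-3-[4-hydroxy-3-(3-methylbut-2-enyl)phenyl]acrylate, via ortho-prenyl cyclohexadienone 5 (not isolated)
Conditions: PhNEt2 (degassed), 150 °C, Ar
Reagents that add atoms: none
Why: Aromatic Claisen rearrangement: a concerted suprafacial [3,3]-sigmatropic shift through a chair-like six-membered transition state breaks the O-C(CH3)2 bond of 4 while the vinyl CH2 terminus bonds to ring carbon 3, giving dienone 5, which tautomerises to phenol 6 and so makes the step irreversible. The closest known reaction type is the thermal rearrangement of aryl 1,1-dimethylallyl (reverse-prenyl) ethers to ortho-prenylphenols, which the geminal methyl groups accelerate. No ring is closed and no stereocentre survives, because the sp3 ring carbon of 5 is flattened on enolisation and the new alkene carries two identical methyl groups. The selectivity needed is ortho over para and sigmatropic shift over heterolysis: ring carbon 1 carries the acrylate, so a further shift to the para position cannot end in an aromatic product, and the two ortho carbons are equivalent, so one regioisomer is expected. The weakly basic, non-ionising amine solvent and the moderate temperature should hold back ionisation of the tertiary ether to the phenol and isoprene and keep acid away from 6, which would otherwise cyclise to a 2,2-dimethylchroman.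

Step 4
Reactants: 7 (S)-3-hydroxybutanoic acid
Product: 8 (S)-3-acetoxybutanoic acid
Conditions: AcCl (neat, excess), 0 °C to rt; evaporate; then THF/H2O, rt
Reagents that add atoms: acetyl chloride, CC(=O)Cl
Why: O-Acetylation of a secondary alcohol with an acyl chloride, which takes place at oxygen and not at the stereogenic carbon, so the (S) configuration is carried over unchanged (the aqueous stir returns any carboxyl-activated material to the free acid).

Step 5
Reactants: 6 methyl (E)-3-[4-hydroxy-3-(3-methylbut-2-enyl)phenyl]acrylate; 8 (S)-3-acetoxybutanoic acid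
Product: 10 methyl (E)-3-[4-[(S)-3-acetoxybutanoyloxy]-3-(3-methylbut-2-enyl)phenyl]acrylate, via O-acylisourea 9 (not isolated)
Conditions: DCC (1.2 equiv), DMAP (cat.), CH2Cl2, 0 °C to rt
Reagents that add atoms: none
Why: Steglich esterification, in which DCC activates acid 8 as O-acylisourea 9 and DMAP serves as acyl-transfer catalyst to the moderately hindered phenol at low temperature, where base-induced loss of acetate from the beta-acetoxy acyl unit should stay slow; the stereocentre is not involved.

Step 6
Reactants: 10 methyl (E)-3-[4-[(S)-3-acetoxybutanoyloxy]-3-(3-methylbut-2-enyl)phenyl]acrylate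
Product: 12 methyl (E)-3-[4-[(S)-3-acetoxybutanoyloxy]-3-[3-hydroxy-3-methyl-2-(phenylselanyl)butyl]phenyl]acrylate (both epimers at the selenium-bearing carbon), via seleniranium chloride 11 (not isolated)
Conditions: PhSeCl (1.1 equiv), MeCN/H2O (5:1), 0 °C to rt
Reagents that add atoms: benzeneselenenyl chloride, Cl[Se]c1ccccc1; water, O
Why: Electrophilic hydroxyselenation, in which PhSeCl forms seleniranium ion 11 only on the electron-rich trisubstituted prenyl alkene (the enoate alkene is too electron-poor) and water opens it at the tertiary carbon (Markovnikov), placing OH on the C(CH3)2 carbon and selenium on the adjacent CH; the new selenium-bearing stereocentre forms unselectively, which does not matter because step 7 destroys it.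

Step 7
Reactants: 12 methyl (E)-3-[4-[(S)-3-acetoxybutanoyloxy]-3-[3-hydroxy-3-methyl-2-(phenylselanyl)butyl]phenyl]acrylate
Product: 14 methyl (E)-3-[4-[(S)-3-acetoxybutanoyloxy]-3-[(E)-3-hydroxy-3-methylbut-1-enyl]phenyl]acrylate (CNP0325017.1), via selenoxide 13 (not isolated)
Conditions: NaIO4 (2.5 equiv), THF/H2O, 0 °C to rt
Reagents that add atoms: none
Why: Selenide oxidation followed by selenoxide syn-elimination, in which selenoxide 13 can take a hydrogen only from the benzylic CH2 because the carbinol carbon bears none, and the five-membered cyclic transition state with the aryl and C(CH3)2OH groups apart should give the (E)-styrenyl tertiary allylic alcohol; the excess NaIO4 oxidises the PhSeOH released so that it cannot add back to the alkene.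

**Compound list**

1 | methyl (E)-3-(4-hydroxyphenyl)acrylate (methyl 4-hydroxycinnamate) | COC(=O)/C=C/c1ccc(O)cc1 | starting material
2 | 3-chloro-3-methylbut-1-yne | C#CC(C)(C)Cl | starting material
3 | methyl (E)-3-[4-(2-methylbut-3-yn-2-yloxy)phenyl]acrylate | COC(=O)/C=C/c1ccc(OC(C)(C)C#C)cc1 | intermediate
4 | methyl (E)-3-[4-(2-methylbut-3-en-2-yloxy)phenyl]acrylate | COC(=O)/C=C/c1ccc(OC(C)(C)C=C)cc1 | intermediate
5 | methyl (E)-3-[3-(3-methylbut-2-enyl)-4-oxocyclohexa-1,5-dien-1-yl]acrylate (racemic at ring carbon 3) | COC(=O)/C=C/C1=CC(CC=C(C)C)C(=O)C=C1 | intermediate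
6 | methyl (E)-3-[4-hydroxy-3-(3-methylbut-2-enyl)phenyl]acrylate | COC(=O)/C=C/c1ccc(O)c(CC=C(C)C)c1 | intermediate
7 | (S)-3-hydroxybutanoic acid | C[C@H](O)CC(=O)O | starting material
8 | (S)-3-acetoxybutanoic acid | C[C@H](OC(C)=O)CC(=O)O | intermediate
9 | O-[(S)-3-acetoxybutanoyl]-N,N'-dicyclohexylisourea | C[C@H](OC(C)=O)CC(=O)OC(=NC1CCCCC1)NC1CCCCC1 | intermediate
10 | methyl (E)-3-[4-[(S)-3-acetoxybutanoyloxy]-3-(3-methylbut-2-enyl)phenyl]acrylate | COC(=O)/C=C/c1ccc(OC(=O)C[C@H](C)OC(C)=O)c(CC=C(C)C)c1 | intermediate
11 | 2,2-dimethyl-1-phenylseleniranium chloride carrying the aryl-CH2 group on ring carbon 3 (aryl = 2-[(S)-3-acetoxybutanoyloxy]-5-[(E)-2-methoxycarbonylvinyl]phenyl) | COC(=O)/C=C/c1ccc(OC(=O)C[C@H](C)OC(C)=O)c(CC2C(C)(C)[Se+]2c2ccccc2)c1.[Cl-] | intermediate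
12 | methyl (E)-3-[4-[(S)-3-acetoxybutanoyloxy]-3-[3-hydroxy-3-methyl-2-(phenylselanyl)butyl]phenyl]acrylate (both epimers at the selenium-bearing carbon) | COC(=O)/C=C/c1ccc(OC(=O)C[C@H](C)OC(C)=O)c(CC([Se]c2ccccc2)C(C)(C)O)c1 | intermediate
13 | methyl (E)-3-[4-[(S)-3-acetoxybutanoyloxy]-3-[3-hydroxy-3-methyl-2-(phenylseleninyl)butyl]phenyl]acrylate | COC(=O)/C=C/c1ccc(OC(=O)C[C@H](C)OC(C)=O)c(CC([Se](=O)c2ccccc2)C(C)(C)O)c1 | intermediate
14 | methyl (E)-3-[4-[(S)-3-acetoxybutanoyloxy]-3-[(E)-3-hydroxy-3-methylbut-1-enyl]phenyl]acrylate | COC(=O)/C=C/c1ccc(OC(=O)C[C@H](C)OC(C)=O)c(/C=C/C(C)(C)O)c1 | target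

**Step count**

Total steps: 7. Longest linear sequence: 6 (steps 1, 2, 3, 5, 6, 7); step 4 is a one-step side branch.

**Steps most likely to fail, with fallbacks**

Step 3 (key step). Heterolysis of the tertiary O-C bond may outrun the concerted shift, with loss of the allyl unit as isoprene and return of the phenol. Alternatively, traces of acid may make the new ortho-prenylphenol close onto its own alkene. The fallback abandons the oxygen-to-carbon transfer and installs the finished arm by cross-coupling:
- It sets out from 1, which is iodinated ortho to the hydroxyl (N-iodosuccinimide, cat. TsOH, MeCN, rt) to give methyl (E)-3-(4-hydroxy-3-iodophenyl)acrylate F1.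
- F1 is esterified with 8 (DCC, cat. DMAP, CH2Cl2, 0 °C) to give methyl (E)-3-[4-[(S)-3-acetoxybutanoyloxy]-3-iodophenyl]acrylate F2.
- A Heck reaction of F2 with 2-methylbut-3-en-2-ol (Pd(OAc)2, Bu4NCl, NaHCO3, DMF, 50 °C) should then give the (E)-styrenyl tertiary alcohol directly, because the carbinol carbon has no hydrogen and beta-hydride elimination can only go toward the ring side.
- The fallback comes back to the route at 14. Esterifying before the coupling keeps the phenol from cyclising onto the allylic alcohol.

Step 6. Chloride or the nitrile solvent may compete with water for the seleniranium ion, the addition may reverse, or the hydrogen chloride released may cleave the aryl ester, after which the freed phenol would close onto the seleniranium ion. The fallback replaces selenium chemistry by a Schenck ene reaction: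
- It sets out from 10, which is photo-oxygenated with singlet oxygen (O2, visible light above 400 nm, tetraphenylporphyrin, CH2Cl2, 0 °C).
- Abstraction of a benzylic hydrogen with allylic shift of the alkene should give methyl (E)-3-[4-[(S)-3-acetoxybutanoyloxy]-3-[(E)-3-hydroperoxy-3-methylbut-1-enyl]phenyl]acrylate F3.
- F3 is reduced with PPh3 (CH2Cl2, 0 °C) and the fallback comes back to the route at 14.
- The known weakness is competing hydrogen abstraction from a methyl group, so chromatographic removal of the regioisomeric secondary allylic alcohol must be expected.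

Step 2. Hydrogenation may run past the alkene stage, or the cinnamate double bond may be saturated in competition. The fallback avoids hydrogenation altogether:
- It sets out from 1, which is O-allylated directly with tert-butyl 2-methylbut-3-en-2-yl carbonate and Pd(PPh3)4 in THF at 0 °C (decarboxylative Tsuji-Trost reverse prenylation).
- The branched tertiary ether is the kinetic product, so the reaction is stopped before it equilibrates to the linear prenyl ether.
- The fallback comes back to the route at 4 and makes no new compound (F0).

**Further compounds**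

F1 | step 3 | methyl (E)-3-(4-hydroxy-3-iodophenyl)acrylate | COC(=O)/C=C/c1ccc(O)c(I)c1
F2 | step 3 | methyl (E)-3-[4-[(S)-3-acetoxybutanoyloxy]-3-iodophenyl]acrylate | COC(=O)/C=C/c1ccc(OC(=O)C[C@H](C)OC(C)=O)c(I)c1
F3 | step 6 | methyl (E)-3-[4-[(S)-3-acetoxybutanoyloxy]-3-[(E)-3-hydroperoxy-3-methylbut-1-enyl]phenyl]acrylate | COC(=O)/C=C/c1ccc(OC(=O)C[C@H](C)OC(C)=O)c(/C=C/C(C)(C)OO)c1
F0 | step 2 | none | none
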